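**Retrosynthetic overview**

1. Numbering: C1 = CH bearing isobutyryl, C2/C4 = ring ketones, C3 = O-bearing bridgehead, C5 = second bridgehead, C6 = CH2, C7 = CH(prenyl), C8 = C(Me)(homoprenyl), C9 = lactone carbonyl. The strategy rests on C3: it carries oxygen, a prenyl group and the two acyl carbons C2 and C4, so it is the central carbon of a 2-hydroxy-2-prenylmalonate on which both the furan-2,4-dione ring (O, C9, C5, C4, C3) and the eight-membered carbocycle (C1–C8) hang.
2. Key disconnections: C4–C5 (lactone ring, Dieckmann) and C1–C2 (eight-membered ring, ketone–ester Claisen), both back to the two ester carbons of acyloxymalonate 21; the lactone ring closes first, the eight-membered ring second, in one flask.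
3. 21 comes from keto acid 18 by O-alkylation of its carboxylate with diethyl bromomalonate and C-prenylation at C3.
4. 18 comes from acid 5: C6–C5 by Horner–Wadsworth–Emmons olefination and conjugate reduction; vinyl to CH2C(=O)iPr by hydroboration, oxidation, iPrMgCl addition and oxidation.
5. 5 (C7 and C8) comes from geranyl 5-methylhex-4-enoate by an enantioselective Ireland–Claisen rearrangement.

Key step: step 15

Remarks on the chemistry (assumptions):
- The facial preference of the (R,R)-diazaborolidine on ester 3 is taken to be the one that gives (2R,3S)-5; if it is the opposite, the (S,S)-reagent is used and nothing else changes.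
- C5 is carried as a mixture of epimers from step 7 on (it is enolised in step 15); the carbinol centre of 16 and 17 is a mixture and is removed in step 12.
- C1 of the target is an enolisable β-diketone carbon; the (1R) epimer of the target is taken to be the thermodynamically preferred one.
- An alkoxide base is not used in step 15: with a free ketone enolate and an intact C9 ester, C1 would close on C9 (six-membered Claisen) and expel the tartronate. Both enolates are therefore formed first with an amide base.

**Step 1**
Reactants: 1 geraniol; 2 5-methylhex-4-enoic acid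
Product: 3 geranyl 5-methylhex-4-enoate
Conditions: DCC, DMAP (cat.), CH2Cl2, 0 °C → rt
Reagents that add atoms: none
Why: Steglich esterification of a primary allylic alcohol with an unhindered acid; no stereocentre is formed and the E geometry of the geranyl alkene is untouched.

**Step 2**
Reactants: 3 geranyl 5-methylhex-4-enoate
Product: 5 (2R,3S)-3,7-dimethyl-2-(3-methylbut-2-enyl)-3-vinyloct-6-enoic acid, via boron ketene acetal 4 (not isolated)
Conditions: (4R,5R)-2-bromo-4,5-diphenyl-1,3-bis{[3,5-bis(trifluoromethyl)phenyl]sulfonyl}-1,3,2-diazaborolidine (1.1 equiv), iPr2NEt, CH2Cl2, −78 °C, then 4 °C → rt; aqueous work-up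
Reagents that add atoms: none
Why: Enantioselective Ireland–Claisen rearrangement of a chiral boron ketene acetal: Hünig's base in CH2Cl2 is expected to give the Z(O)-enolate, which with the E-geranyl alkene passes through a chair with prenyl and homoprenyl equatorial and C7–H and C8–CH3 axial (2R*,3S* relationship), while the C2-symmetric sulfonamide ligand on boron selects the enolate face, so that C7 and C8 are both set here.

**Step 3**
Reactants: 5 acid
Product: 6 (2R,3S)-3,7-dimethyl-2-(3-methylbut-2-enyl)-3-vinyloct-6-en-1-ol
Conditions: LiAlH4, Et2O, 0 °C → rt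
Reagents that add atoms: none
Why: Hydride reduction of the carboxylic acid to the primary alcohol; the carboxylate cannot epimerise at C7 and the alkenes are inert.

**Step 4**
Reactants: 6 alcohol
Product: 7 (2R,3S)-3,7-dimethyl-2-(3-methylbut-2-enyl)-3-vinyloct-6-enal
Conditions: DMP, CH2Cl2, 0 °C → rt
Reagents that add atoms: none
Why: Dess–Martin oxidation under near-neutral conditions, which should leave the α-stereocentre C7 (shielded by quaternary C8) unepimerised.

**Step 5**
Reactants: 8 trimethyl phosphonoacetate; 9 prenyl bromide
Product: 10 methyl 2-(dimethoxyphosphoryl)-5-methylhex-4-enoate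
Conditions: NaH, THF, 0 °C; then 9, rt (8 in slight excess)
Reagents that add atoms: none
Why: C-alkylation of the phosphonoacetate anion at the primary carbon of the allylic bromide (SN2); the excess of 8 limits dialkylation.

**Step 6**
Reactants: 7 aldehyde; 10 phosphonate
Product: 11 methyl (4S,5S)-5,9-dimethyl-2,4-bis(3-methylbut-2-enyl)-5-vinyldeca-2,8-dienoate (E/Z mixture)
Conditions: NaH, THF, 0 °C; then 7, rt → 40 °C
Reagents that add atoms: none
Why: Horner–Wadsworth–Emmons olefination forms the C5–C6 bond; the alkene geometry is irrelevant because the double bond is reduced next, and the weakly basic phosphonate anion should not epimerise C7.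

**Step 7**
Reactants: 11 enoate
Product: 12 methyl (2RS,4S,5S)-5,9-dimethyl-2,4-bis(3-methylbut-2-enyl)-5-vinyldec-8-enoate
Conditions: Mg turnings, MeOH, rt
Reagents that add atoms: none
Why: Dissolving-metal conjugate reduction (Mg/MeOH) of the α,β-unsaturated ester, which leaves isolated vinyl and trisubstituted alkenes alone; C5 forms as a mixture, which does not matter.

**Step 8**
Reactants: 12 ester
Product: 14 methyl (2RS,4S,5S)-5-(2-hydroxyethyl)-5,9-dimethyl-2,4-bis(3-methylbut-2-enyl)dec-8-enoate, via B-alkyl-9-BBN adduct 13 (not isolated)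
Conditions: 9-BBN, THF, 0 °C → rt; then aq. NaOH, H2O2, 0 °C
Reagents that add atoms: hydrogen peroxide, OO
Why: Anti-Markovnikov hydroboration–oxidation; 9-BBN strongly prefers the monosubstituted vinyl group over the three trisubstituted alkenes and does not touch the ester.

**Step 9**
Reactants: 14 primary alcohol
Product: 15 methyl (2RS,4S,5S)-5,9-dimethyl-2,4-bis(3-methylbut-2-enyl)-5-(2-oxoethyl)dec-8-enoate
Conditions: DMP, CH2Cl2, 0 °C → rt
Reagents that add atoms: none
Why: Dess–Martin oxidation of a primary alcohol to the aldehyde without over-oxidation.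

**Step 10**
Reactants: 15 aldehyde
Product: 16 methyl (2RS,4S,5S)-5-(2-hydroxy-3-methylbutyl)-5,9-dimethyl-2,4-bis(3-methylbut-2-enyl)dec-8-enoate (carbinol epimers)
Conditions: iPrMgCl, THF, −78 °C
Reagents that add atoms: isopropylmagnesium chloride, CC(C)[Mg]Cl
Why: Grignard addition to the aldehyde, which at −78 °C is far more electrophilic than the α-branched methyl ester; the new carbinol centre is oxidised away in step 12.

**Step 11**
Reactants: 16 hydroxy ester
Product: 17 (2RS,4S,5S)-5-(2-hydroxy-3-methylbutyl)-5,9-dimethyl-2,4-bis(3-methylbut-2-enyl)dec-8-enoic acid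
Conditions: LiOH, THF/MeOH/H2O, 50 °C; then 1 M HCl, 0 °C
Reagents that add atoms: lithium hydroxide, [Li+].[OH-]
Why: Saponification is done before the ketone exists, so that no ketone enolate can close on the ester in a six-membered Claisen condensation.

**Step 12**
Reactants: 17 hydroxy acid
Product: 18 (2RS,4S,5S)-5,9-dimethyl-5-(3-methyl-2-oxobutyl)-2,4-bis(3-methylbut-2-enyl)dec-8-enoic acid
Conditions: DMP, CH2Cl2, rt
Reagents that add atoms: none
Why: Dess–Martin oxidation of the secondary alcohol to the isopropyl ketone; the free carboxylic acid is tolerated.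

**Step 13**
Reactants: 18 keto acid; 19 diethyl bromomalonate
Product: 20 diethyl 2-acyloxymalonate of 18
Conditions: Cs2CO3 (0.5 equiv), DMF, rt; then 19 (1.0 equiv)
Reagents that add atoms: none
Why: SN2 displacement of bromide from the doubly activated secondary bromide by the caesium carboxylate, which joins C3 to the carboxyl oxygen without acylating a hindered tertiary alcohol.

**Step 14**
Reactants: 20 acyloxymalonate; 9 prenyl bromide
Product: 21 diethyl 2-acyloxy-2-(3-methylbut-2-enyl)malonate of 18 (precursor of the key step)
Conditions: Cs2CO3 (1.1 equiv), DMF, 0 °C → rt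
Reagents that add atoms: none
Why: C-alkylation of the malonate anion, whose C–H is many pKa units more acidic than the ketone and ester α-hydrogens, so carbonate touches only C3; C3 stays prochiral because its two ester groups are identical.

**Step 15**
Reactants: 21 acyloxymalonate
Product: 25 CNP0121153.1 (target), via dilithium dienolate 22 (not isolated), via furandione lithium enolate 23 (not isolated), via lithium diketonate 24 (not isolated)
Conditions: LDA (3.0 equiv), THF, −78 °C, 1 h; then −78 → 23 °C (40 °C if needed); 1 M HCl, 0 °C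
Reagents that add atoms: none
Why: Proposed new method: LDA first converts 21 at −78 °C into the ester/ketone dienolate 22, so that C9 and the isobutyryl carbon are enolate carbons and not electrophiles while both nucleophiles exist, and on warming the C5 enolate closes 5-exo-trig on either malonate ester (C4–C5, lactone ring; closest known reaction: Lacey–Dieckmann cyclisation of α-acyloxy esters to furan-2,4-diones), giving 23 and lithium ethoxide. Because 23 has no acidic hydrogen between its carbonyls the ethoxide can reopen it, so the C3 and C5 configurations stay exchangeable. The C1 enolate then acylates on the second malonyl carbonyl (C1–C2, eight-membered ring; closest known reaction: intramolecular ketone–ester Claisen condensation), either directly by 8-exo-trig attack on the ester cis to the C6 chain or, more probably, by 6-exo addition to the ring ketone C4, C4–C5 fragmentation to a nine-membered keto lactone and 5-exo reclosure of the C5 enolate on the remaining ester, which leads to the same bicycle because C2 and C4 are interchangeable. The β-diketone formed is deprotonated at C1 by the third equivalent of base, and diketonate 24 is the one member of the manifold that does not revert. C3 and C5 are fixed relative to each other by the bicycle (the O–C9 bridge spans one face only), relative to C7 by the preference for the bicycle whose C7 prenyl group points away from the C2–C3–C4 arc, and C1 by equilibration of the β-diketone on work-up. The step needs C1 to be acylated by a malonyl carbon and not by C9 (six-membered Claisen closure with loss or opening of the tartronate unit), which the double deprotonation and the absence of external alkoxide are meant to secure, and it needs the right one of the two cis bicycles, for which only the conformational argument speaks.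

**Compound list**

1 | geraniol | CC(C)=CCC/C(C)=C/CO | starting material
2 | 5-methylhex-4-enoic acid | CC(C)=CCCC(O)=O | starting material
3 | geranyl 5-methylhex-4-enoate | CC(C)=CCCC(=O)OC/C=C(\C)CCC=C(C)C | intermediate
4 | Z(O)-boron ketene acetal of 3 with the (4R,5R)-diazaborolidine | CC(C)=CC/C=C(\OB1N(S(=O)(=O)c2cc(cc(c2)C(F)(F)F)C(F)(F)F)[C@H](c2ccccc2)[C@@H](c2ccccc2)N1S(=O)(=O)c1cc(cc(c1)C(F)(F)F)C(F)(F)F)OC/C=C(\C)CCC=C(C)C | intermediate (not isolated)
5 | (2R,3S)-3,7-dimethyl-2-(3-methylbut-2-enyl)-3-vinyloct-6-enoic acid | CC(C)=CCC[C@@](C)(C=C)[C@@H](CC=C(C)C)C(O)=O | intermediate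
6 | (2R,3S)-3,7-dimethyl-2-(3-methylbut-2-enyl)-3-vinyloct-6-en-1-ol | CC(C)=CCC[C@@](C)(C=C)[C@@H](CC=C(C)C)CO | intermediate
7 | (2R,3S)-3,7-dimethyl-2-(3-methylbut-2-enyl)-3-vinyloct-6-enal | CC(C)=CCC[C@@](C)(C=C)[C@@H](CC=C(C)C)C=O | intermediate
8 | trimethyl phosphonoacetate | COC(=O)CP(=O)(OC)OC | starting material
9 | prenyl bromide (1-bromo-3-methylbut-2-ene) | CC(C)=CCBr | starting material
10 | methyl 2-(dimethoxyphosphoryl)-5-methylhex-4-enoate | COC(=O)C(CC=C(C)C)P(=O)(OC)OC | intermediate
11 | methyl (4S,5S)-5,9-dimethyl-2,4-bis(3-methylbut-2-enyl)-5-vinyldeca-2,8-dienoate (E/Z) | CC(C)=CCC[C@@](C)(C=C)[C@@H](CC=C(C)C)C=C(CC=C(C)C)C(=O)OC | intermediate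
12 | methyl (2RS,4S,5S)-5,9-dimethyl-2,4-bis(3-methylbut-2-enyl)-5-vinyldec-8-enoate | CC(C)=CCC[C@@](C)(C=C)[C@@H](CC=C(C)C)CC(CC=C(C)C)C(=O)OC | intermediate
13 | B-alkyl-9-BBN adduct of 12 (boron on the terminal vinyl carbon) | CC(C)=CCC[C@@](C)(CCB1C2CCCC1CCC2)[C@@H](CC=C(C)C)CC(CC=C(C)C)C(=O)OC | intermediate (not isolated)
14 | methyl (2RS,4S,5S)-5-(2-hydroxyethyl)-5,9-dimethyl-2,4-bis(3-methylbut-2-enyl)dec-8-enoate | CC(C)=CCC[C@@](C)(CCO)[C@@H](CC=C(C)C)CC(CC=C(C)C)C(=O)OC | intermediate
15 | methyl (2RS,4S,5S)-5,9-dimethyl-2,4-bis(3-methylbut-2-enyl)-5-(2-oxoethyl)dec-8-enoate | CC(C)=CCC[C@@](C)(CC=O)[C@@H](CC=C(C)C)CC(CC=C(C)C)C(=O)OC | intermediate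
16 | methyl (2RS,4S,5S)-5-(2-hydroxy-3-methylbutyl)-5,9-dimethyl-2,4-bis(3-methylbut-2-enyl)dec-8-enoate | CC(C)=CCC[C@@](C)(CC(O)C(C)C)[C@@H](CC=C(C)C)CC(CC=C(C)C)C(=O)OC | intermediate
17 | (2RS,4S,5S)-5-(2-hydroxy-3-methylbutyl)-5,9-dimethyl-2,4-bis(3-methylbut-2-enyl)dec-8-enoic acid | CC(C)=CCC[C@@](C)(CC(O)C(C)C)[C@@H](CC=C(C)C)CC(CC=C(C)C)C(O)=O | intermediate
18 | (2RS,4S,5S)-5,9-dimethyl-5-(3-methyl-2-oxobutyl)-2,4-bis(3-methylbut-2-enyl)dec-8-enoic acid | CC(C)=CCC[C@@](C)(CC(=O)C(C)C)[C@@H](CC=C(C)C)CC(CC=C(C)C)C(O)=O | intermediate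
19 | diethyl bromomalonate | CCOC(=O)C(Br)C(=O)OCC | starting material
20 | diethyl 2-acyloxymalonate of 18 | CC(C)=CCC[C@@](C)(CC(=O)C(C)C)[C@@H](CC=C(C)C)CC(CC=C(C)C)C(=O)OC(C(=O)OCC)C(=O)OCC | intermediate
21 | diethyl 2-acyloxy-2-(3-methylbut-2-enyl)malonate of 18 (C5 epimers; C7 S, C8 S) | CC(C)=CCC[C@@](C)(CC(=O)C(C)C)[C@@H](CC=C(C)C)CC(CC=C(C)C)C(=O)OC(CC=C(C)C)(C(=O)OCC)C(=O)OCC | intermediate
22 | dilithium dienolate of 21 (C5 ester enolate and C1 ketone enolate) | CC(C)=CCC[C@@](C)(C=C(O[Li])C(C)C)[C@@H](CC=C(C)C)CC(CC=C(C)C)=C(O[Li])OC(CC=C(C)C)(C(=O)OCC)C(=O)OCC | intermediate (not isolated)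
23 | 3,5-diprenyl-5-ethoxycarbonylfuran-2,4-dione carrying the C1 lithium enolate chain (isomer with the ester cis to the C6 chain shown; C3/C5 isomers interconvert) | CC(C)=CCC[C@@](C)(C=C(O[Li])C(C)C)[C@@H](CC=C(C)C)C[C@@]1(CC=C(C)C)C(=O)O[C@@](CC=C(C)C)(C(=O)OCC)C1=O | intermediate (not isolated)
24 | lithium β-diketonate of the target (C1 deprotonated) | CC(C)=CCC[C@]1(C)[C@@H](CC=C(C)C)C[C@@]2(CC=C(C)C)C(=O)O[C@@](CC=C(C)C)(C(=O)C1=C(O[Li])C(C)C)C2=O | intermediate (not isolated)
25 | CNP0121153.1, (1R,3S,5R,7S,8R) in the numbering of the overview | CC(C)=CCC[C@]1(C)[C@@H](CC=C(C)C)C[C@@]2(CC=C(C)C)C(=O)O[C@@](CC=C(C)C)(C(=O)[C@H]1C(=O)C(C)C)C2=O | target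

**Step count**

Total: 15 steps. Longest linear sequence: 14 steps (1–4, 6–15 from geraniol; step 5 is a side branch).

**Three steps most likely to fail**

1. Step 15 (proposed new method). What may go wrong: C1 is acylated through a six-membered transition state by C9 (after proton return to C5, or on the lactone carbonyl), so that the tartronate unit is lost or the lactone ring is opened; or the equilibria settle on both cis bicycles without selection.
Fallback, from 21 back to the route at 25: the one-flask funnel is given up for three separate operations of known type, with isolation and stereochemical sorting after each. Compound 21 is treated with LDA (2.0 equiv) in THF at −78 → −40 °C and quenched cold with acetic acid; this stops after the Lacey–Dieckmann closure and should give the keto furandione F1 as C3/C5 isomers. F1 with KOtBu (1.0 equiv) in THF at 0 °C should undergo the known ring enlargement of α-substituted cyclic β-keto esters (the side-chain ketone enolate adds to the ring ketone C4 and the aldolate cleaves C4–C5) to the nine-membered keto lactone F2, which rests as its β-diketonate; its C3 epimers are separated. The epimer with the C3 configuration of the target is then treated with LDA (2.2 equiv) in THF at −78 → 0 °C, so that the C5 enolate closes by transannular 5-exo Dieckmann condensation on the remaining ethyl ester to give 25.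

2. Step 2. What may go wrong: incomplete control of the boron enolate geometry, slow rearrangement to the quaternary centre with competing enolate decomposition, or insufficient facial selectivity.
Fallback, from 3 back to the route at 6: reagent control is replaced by resolution. Ester 3 is rearranged as its racemic silyl ketene acetal (LDA, THF/DMPU, TMSCl, −78 °C → rt, Z(O)-enolate conditions, then aqueous work-up) to the racemic (2R*,3S*) acid, that is 5 together with its enantiomer, the ent-acid F3. DCC/DMAP coupling of the racemate with (S)-4-benzyl-2-oxazolidinone should give two diastereomeric imides, the imide of 5 F4 and the imide of the ent-acid F5, which are separated by chromatography and assigned by correlation with material from step 2 or by X-ray. LiBH4 (Et2O, H2O, 0 °C) cleaves F4 to alcohol 6 and returns the auxiliary.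

3. Step 6. What may go wrong: slow addition of the fully substituted phosphonate carbanion to the hindered aldehyde, with epimerisation at C7 during the longer reaction time.
Fallback, from 7 back to the route at 12: the prenyl group at C5 is introduced after the olefination. Aldehyde 7 is olefinated with unsubstituted trimethyl phosphonoacetate 8 under Masamune–Roush conditions (LiCl, DBU, MeCN, rt) to the disubstituted enoate F6. Mg/MeOH reduces it to the saturated ester F7. Enolisation of F7 with LDA (THF, −78 °C) and alkylation with prenyl bromide 9 gives 12 as the same C5 epimer mixture.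

**Further compounds**

F1 | step 15 | keto furandione: 3,5-diprenyl-5-ethoxycarbonylfuran-2,4-dione with the free ketone chain on C5 (C3/C5 isomers) | CC(C)=CCC[C@@](C)(CC(=O)C(C)C)[C@@H](CC=C(C)C)CC1(CC=C(C)C)C(=O)OC(CC=C(C)C)(C(=O)OCC)C1=O
F2 | step 15 | nine-membered keto lactone (ring C1, C4, C3, O, C9, C5, C6, C7, C8; C1 bears isobutyryl, C3 bears prenyl and CO2Et; C1, C3, C5 epimers) | CC(C)=CCC[C@]1(C)[C@@H](CC=C(C)C)CC(CC=C(C)C)C(=O)OC(CC=C(C)C)(C(=O)OCC)C(=O)C1C(=O)C(C)C
F3 | step 2 | (2S,3R)-3,7-dimethyl-2-(3-methylbut-2-enyl)-3-vinyloct-6-enoic acid (enantiomer of 5) | CC(C)=CCC[C@](C)(C=C)[C@H](CC=C(C)C)C(O)=O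
F4 | step 2 | N-acyl (S)-4-benzyl-2-oxazolidinone of 5 | CC(C)=CCC[C@@](C)(C=C)[C@@H](CC=C(C)C)C(=O)N1[C@@H](Cc2ccccc2)COC1=O
F5 | step 2 | N-acyl (S)-4-benzyl-2-oxazolidinone of F3 | CC(C)=CCC[C@](C)(C=C)[C@H](CC=C(C)C)C(=O)N1[C@@H](Cc2ccccc2)COC1=O
F6 | step 6 | methyl (2E,4S,5S)-5,9-dimethyl-4-(3-methylbut-2-enyl)-5-vinyldeca-2,8-dienoate | CC(C)=CCC[C@@](C)(C=C)[C@@H](CC=C(C)C)/C=C/C(=O)OC
F7 | step 6 | methyl (4R,5S)-5,9-dimethyl-4-(3-methylbut-2-enyl)-5-vinyldec-8-enoate | CC(C)=CCC[C@@](C)(C=C)[C@@H](CC=C(C)C)CCC(=O)OC
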